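**Plan**

- Retrosynthesis: ring C of the (3R)-isoflavan is cut at C2–C3 and O1–C8a together, so C2 and O1 leave as one formaldehyde unit. For this, C4 is raised to a ketone and C8a carries fluoride. The resulting deoxybenzoin is then cut at C3–C1' (ketone α-arylation) and at C4–C4a (aryl Grignard acylation).
- Enabling feature: C3 sits between ring B and C4, so a C4 carbonyl makes it an enolisable benzylic CH2. C8a of ring A is ortho to that carbonyl and meta to the C5 and C7 oxygens, so an alkoxide can displace fluoride there.
- Forward: a ring A block (C8a–F, C8 formyl masked as dioxolane, C5-OMe and C7-OMOM differentiated early) and a ring B block (prenyl placed between two MOM ethers) are joined as a deoxybenzoin. Ring C, the only ring built, closes in the key step.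
- Stereochemistry: C3 is formed racemic and epimerisable in the key step. It is fixed as (R) by Ru-catalysed transfer hydrogenation with dynamic kinetic resolution, giving the cis-(3R,4R) alcohol. The helper C4 oxygen is then removed by a radical deoxygenation that does not touch C3.
- End: one acid step removes three MOM groups and the dioxolane. Isoflavan numbering (O1, C2, C3, C4, C4a, C5–C8, C8a; ring B primed) is used throughout.

Key step: step 10

Assumption: 2-fluoro-4,6-dimethoxybenzaldehyde (1), the Vilsmeier–Haack product of 1-fluoro-3,5-dimethoxybenzene, is taken as a purchased material, as is resorcinol (8).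

**Route**

Step 1
Reactants: 1 2-fluoro-4,6-dimethoxybenzaldehyde
Product: 2 2-fluoro-6-hydroxy-4-methoxybenzaldehyde
Conditions: BCl3 (1.1 equiv), CH2Cl2, −78 → 0 °C; aqueous work-up
Reagents that add atoms: none
Why: Chelation-controlled Lewis-acid ether cleavage; boron bound to the formyl oxygen should cleave only the ortho methoxy group, which becomes the C7 oxygen, and leave the para methoxy group (later C5-OMe).

Step 2
Reactants: 2 2-fluoro-6-hydroxy-4-methoxybenzaldehyde
Product: 3 3-bromo-2-fluoro-6-hydroxy-4-methoxybenzaldehyde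
Conditions: NBS (1.0 equiv), MeCN, 0 °C
Reagents that add atoms: N-bromosuccinimide, O=C1CCC(=O)N1Br
Why: Electrophilic aromatic bromination should go para to the free phenol and ortho to OMe, the same site preference as the 5-bromination of 2-hydroxy-4-methoxybenzaldehyde; this marks the future C4a.

Step 3
Reactants: 3 3-bromo-2-fluoro-6-hydroxy-4-methoxybenzaldehyde
Product: 4 4-bromo-2-(1,3-dioxolan-2-yl)-3-fluoro-5-methoxyphenol
Conditions: HOCH2CH2OH, p-TsOH (cat.), toluene, reflux, Dean–Stark
Reagents that add atoms: ethylene glycol, OCCO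
Why: Acid-catalysed acetalisation with azeotropic water removal masks the future C8 formyl group against the organometallic, enolate and hydride steps.

Step 4
Reactants: 4 4-bromo-2-(1,3-dioxolan-2-yl)-3-fluoro-5-methoxyphenol
Product: 5 2-[3-bromo-2-fluoro-4-methoxy-6-(methoxymethoxy)phenyl]-1,3-dioxolane
Conditions: NaH, MOMCl, DMF, 0 °C → rt
Reagents that add atoms: chloromethyl methyl ether, COCCl
Why: Williamson-type O-alkylation of the phenoxide (MOM protection) under basic conditions that leave the acetal intact.

Step 5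
Reactants: 5 2-[3-bromo-2-fluoro-4-methoxy-6-(methoxymethoxy)phenyl]-1,3-dioxolane
Product: 7 1-[3-(1,3-dioxolan-2-yl)-2-fluoro-6-methoxy-4-(methoxymethoxy)phenyl]ethan-1-one, via arylmagnesium chloride 6 (not isolated)
Conditions: iPrMgCl·LiCl, THF, 0 → 25 °C; then MeC(O)N(OMe)Me, 0 °C → rt; aqueous NH4Cl
Reagents that add atoms: N-methoxy-N-methylacetamide, CC(=O)N(C)OC
Why: Knochel bromine–magnesium exchange, helped by the flanking F and OMe, followed by Weinreb ketone synthesis; the magnesium species is used because an ortho-fluoroaryllithium would lose LiF to an aryne on warming.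

Step 6
Reactants: 8 resorcinol
Product: 9 1,3-bis(methoxymethoxy)benzene
Conditions: NaH, MOMCl, DMF, 0 °C → rt
Reagents that add atoms: chloromethyl methyl ether, COCCl
Why: Double Williamson-type MOM protection; the two OMOM groups later direct both metalations of ring B.

Step 7
Reactants: 9 1,3-bis(methoxymethoxy)benzene
Product: 11 1,3-bis(methoxymethoxy)-2-(3-methylbut-2-en-1-yl)benzene, via 2,6-bis(methoxymethoxy)phenyllithium 10 (not isolated)
Conditions: n-BuLi, THF, 0 °C → rt; CuBr·SMe2 (cat.), prenyl bromide, −78 °C → rt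
Reagents that add atoms: prenyl bromide, CC(C)=CCBr
Why: Directed ortho-metalation at the position between the two OMOM groups, then copper-mediated allylation, which favours attack at the primary carbon of prenyl bromide.

Step 8
Reactants: 11 1,3-bis(methoxymethoxy)-2-(3-methylbut-2-en-1-yl)benzene
Product: 13 1-bromo-2,4-bis(methoxymethoxy)-3-(3-methylbut-2-en-1-yl)benzene, via aryllithium 12 (not isolated)
Conditions: n-BuLi, TMEDA, THF, 0 °C; BrCCl2CCl2Br, −78 °C → rt
Reagents that add atoms: 1,2-dibromo-1,1,2,2-tetrachloroethane, BrC(Cl)(Cl)C(Cl)(Cl)Br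
Why: Second directed ortho-metalation at the only remaining position ortho to an OMOM group, then bromine transfer to the aryllithium; NBS is avoided because of the prenyl alkene.

Step 9
Reactants: 7 1-[3-(1,3-dioxolan-2-yl)-2-fluoro-6-methoxy-4-(methoxymethoxy)phenyl]ethan-1-one; 13 1-bromo-2,4-bis(methoxymethoxy)-3-(3-methylbut-2-en-1-yl)benzene
Product: 14 2-[2,4-bis(methoxymethoxy)-3-(3-methylbut-2-en-1-yl)phenyl]-1-[3-(1,3-dioxolan-2-yl)-2-fluoro-6-methoxy-4-(methoxymethoxy)phenyl]ethan-1-one
Conditions: Pd2(dba)3 (cat.), XPhos, K3PO4, toluene, 80 °C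
Reagents that add atoms: none
Why: Palladium-catalysed ketone α-arylation (Buchwald–Hartwig type) forms C3–C1'; the non-nucleophilic phosphate base spares the activated C–F bond, and the bulky ligand with the ortho-substituted bromide should stop at mono-arylation.

Step 10
Reactants: 14 the deoxybenzoin from step 9
Product: 16 racemic 3-[2,4-bis(methoxymethoxy)-3-(3-methylbut-2-en-1-yl)phenyl]-8-(1,3-dioxolan-2-yl)-5-methoxy-7-(methoxymethoxy)chroman-4-one, via aldol adduct 15 (not isolated)
Conditions: (CH2O)n (1.2 equiv), K2CO3, DMSO, 25 → 50 °C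
Reagents that add atoms: formaldehyde (from paraformaldehyde), C=O
Why: K2CO3 in DMSO enolises the C3 methylene of 14 (flanked by the C4 carbonyl and ring B); the enolate adds to formaldehyde to give aldolate 15, whose primary alkoxide attacks C8a, where the ortho C4 carbonyl stabilises the Meisenheimer adduct before fluoride leaves. The closest known reaction type is the aldol addition/intramolecular SNAr O-arylation sequence that turns 2-fluoroaryl ketones and aldehydes into chroman-4-ones, run here as one domino operation on a deoxybenzoin with formaldehyde. Ring C closes as a six-membered ring by addition–elimination of oxygen at the sp2 carbon C8a (6-exo-trig with respect to the C8–C8a π bond). The new C3 stereocentre is formed racemic and is deliberately left epimerisable α to C4=O; it is controlled in step 11. The step needs mono-hydroxymethylation and O-arylation at C8a only: retro-aldol, second hydroxymethylation and dehydration/rehydration are reversible and drain into the irreversible loss of fluoride, C8a is the only carbon with a leaving group, the C5 and C7 oxygens are meta to it and so do not deactivate the substitution, and the acetal, MOM ethers and prenyl group are inert to carbonate.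

Step 11
Reactants: 16 the racemic isoflavanone from step 10
Product: 17 (3R,4R)-3-[2,4-bis(methoxymethoxy)-3-(3-methylbut-2-en-1-yl)phenyl]-8-(1,3-dioxolan-2-yl)-5-methoxy-7-(methoxymethoxy)chroman-4-ol
Conditions: RuCl[(R,R)-TsDPEN](p-cymene) (cat.), HCO2H/Et3N (amine-rich), EtOAc, 40 °C
Reagents that add atoms: none
Why: Noyori–Ikariya asymmetric transfer hydrogenation with dynamic kinetic resolution; Et3N should interconvert the C3 epimers through the enol, the (R,R) catalyst should set (4R) in the sense known for aryl ketones, and hydride delivery anti to the 3-aryl group should make the cis-(3R,4R) alcohol the fast-formed product, while the amine-rich medium protects the acetal and MOM ethers.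

Step 12
Reactants: 17 the (3R,4R)-alcohol from step 11
Product: 18 O-[(3R,4R)-3-[2,4-bis(methoxymethoxy)-3-(3-methylbut-2-en-1-yl)phenyl]-8-(1,3-dioxolan-2-yl)-5-methoxy-7-(methoxymethoxy)chroman-4-yl] S-methyl carbonodithioate
Conditions: NaH, THF, 0 °C; CS2; MeI, 0 °C → rt
Reagents that add atoms: carbon disulfide, S=C=S; iodomethane, CI
Why: Xanthate formation from the sodium alkoxide (first half of a Barton–McCombie deoxygenation); C3 is no longer acidic, so the base cannot epimerise it.

Step 13
Reactants: 18 the xanthate from step 12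
Product: 19 (3R)-3-[2,4-bis(methoxymethoxy)-3-(3-methylbut-2-en-1-yl)phenyl]-8-(1,3-dioxolan-2-yl)-5-methoxy-7-(methoxymethoxy)chromane
Conditions: Bu3SnH, AIBN (cat.), toluene, 90 °C
Reagents that add atoms: none
Why: Barton–McCombie radical deoxygenation; the benzylic C4 radical is quenched by the tin hydride without involving C3, thermal syn-elimination is disfavoured because H3 is trans to the C4 oxygen, and the neutral radical path avoids a C4 cation that the 2'-oxygen could trap.

Step 14
Reactants: 19 the protected (3R)-isoflavan from step 13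
Product: 20 (3R)-3-[2,4-dihydroxy-3-(3-methylbut-2-en-1-yl)phenyl]-7-hydroxy-5-methoxychromane-8-carbaldehyde
Conditions: aqueous HCl (2 M), MeOH/THF, 40 °C
Reagents that add atoms: water, O
Why: Acid hydrolysis of the three MOM acetals and the dioxolane in one operation; dilute acid at mild temperature is chosen so that the prenyl group is not cyclised onto the neighbouring phenols, and C3 carries no acidic or ionisable neighbour.

**Compound list**

1 | 2-fluoro-4,6-dimethoxybenzaldehyde | COc1cc(OC)c(C=O)c(F)c1 | starting material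
2 | 2-fluoro-6-hydroxy-4-methoxybenzaldehyde | COc1cc(O)c(C=O)c(F)c1 | intermediate
3 | 3-bromo-2-fluoro-6-hydroxy-4-methoxybenzaldehyde | COc1cc(O)c(C=O)c(F)c1Br | intermediate
4 | 4-bromo-2-(1,3-dioxolan-2-yl)-3-fluoro-5-methoxyphenol | COc1cc(O)c(C2OCCO2)c(F)c1Br | intermediate
5 | 2-[3-bromo-2-fluoro-4-methoxy-6-(methoxymethoxy)phenyl]-1,3-dioxolane | COCOc1cc(OC)c(Br)c(F)c1C1OCCO1 | intermediate
6 | [3-(1,3-dioxolan-2-yl)-2-fluoro-6-methoxy-4-(methoxymethoxy)phenyl]magnesium chloride (not isolated) | COCOc1cc(OC)c([Mg]Cl)c(F)c1C1OCCO1 | intermediate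
7 | 1-[3-(1,3-dioxolan-2-yl)-2-fluoro-6-methoxy-4-(methoxymethoxy)phenyl]ethan-1-one | CC(=O)c1c(OC)cc(OCOC)c(C2OCCO2)c1F | intermediate
8 | resorcinol | Oc1cccc(O)c1 | starting material
9 | 1,3-bis(methoxymethoxy)benzene | COCOc1cccc(OCOC)c1 | intermediate
10 | 2,6-bis(methoxymethoxy)phenyllithium (not isolated) | [Li]c1c(OCOC)cccc1OCOC | intermediate
11 | 1,3-bis(methoxymethoxy)-2-(3-methylbut-2-en-1-yl)benzene | COCOc1cccc(OCOC)c1CC=C(C)C | intermediate
12 | [2,4-bis(methoxymethoxy)-3-(3-methylbut-2-en-1-yl)phenyl]lithium (not isolated) | [Li]c1ccc(OCOC)c(CC=C(C)C)c1OCOC | intermediate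
13 | 1-bromo-2,4-bis(methoxymethoxy)-3-(3-methylbut-2-en-1-yl)benzene | COCOc1ccc(Br)c(OCOC)c1CC=C(C)C | intermediate
14 | 2-[2,4-bis(methoxymethoxy)-3-(3-methylbut-2-en-1-yl)phenyl]-1-[3-(1,3-dioxolan-2-yl)-2-fluoro-6-methoxy-4-(methoxymethoxy)phenyl]ethan-1-one | COCOc1ccc(CC(=O)c2c(OC)cc(OCOC)c(C3OCCO3)c2F)c(OCOC)c1CC=C(C)C | intermediate
15 | racemic 2-[2,4-bis(methoxymethoxy)-3-(3-methylbut-2-en-1-yl)phenyl]-1-[3-(1,3-dioxolan-2-yl)-2-fluoro-6-methoxy-4-(methoxymethoxy)phenyl]-3-hydroxypropan-1-one (aldol adduct, not isolated) | COCOc1ccc(C(CO)C(=O)c2c(OC)cc(OCOC)c(C3OCCO3)c2F)c(OCOC)c1CC=C(C)C | intermediate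
16 | racemic 3-[2,4-bis(methoxymethoxy)-3-(3-methylbut-2-en-1-yl)phenyl]-8-(1,3-dioxolan-2-yl)-5-methoxy-7-(methoxymethoxy)chroman-4-one | COc1cc(OCOC)c(C3OCCO3)c2c1C(=O)C(c1ccc(OCOC)c(CC=C(C)C)c1OCOC)CO2 | intermediate
17 | (3R,4R)-3-[2,4-bis(methoxymethoxy)-3-(3-methylbut-2-en-1-yl)phenyl]-8-(1,3-dioxolan-2-yl)-5-methoxy-7-(methoxymethoxy)chroman-4-ol | COc1cc(OCOC)c(C3OCCO3)c2c1[C@H](O)[C@H](c1ccc(OCOC)c(CC=C(C)C)c1OCOC)CO2 | intermediate
18 | O-[(3R,4R)-3-[2,4-bis(methoxymethoxy)-3-(3-methylbut-2-en-1-yl)phenyl]-8-(1,3-dioxolan-2-yl)-5-methoxy-7-(methoxymethoxy)chroman-4-yl] S-methyl carbonodithioate | COc1cc(OCOC)c(C3OCCO3)c2c1[C@H](OC(=S)SC)[C@H](c1ccc(OCOC)c(CC=C(C)C)c1OCOC)CO2 | intermediate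
19 | (3R)-3-[2,4-bis(methoxymethoxy)-3-(3-methylbut-2-en-1-yl)phenyl]-8-(1,3-dioxolan-2-yl)-5-methoxy-7-(methoxymethoxy)chromane | COc1cc(OCOC)c(C3OCCO3)c2c1C[C@H](c1ccc(OCOC)c(CC=C(C)C)c1OCOC)CO2 | intermediate
20 | (3R)-3-[2,4-dihydroxy-3-(3-methylbut-2-en-1-yl)phenyl]-7-hydroxy-5-methoxychromane-8-carbaldehyde | COc1cc(O)c(C=O)c2c1C[C@H](c1ccc(O)c(CC=C(C)C)c1O)CO2 | target

**Count**

Total steps: 14. Longest linear sequence: 11 steps (steps 1–5 and 9–14, from compound 1).

**Steps most likely to fail**

1. Step 10 (key step). The hydroxymethyl ketone may be lost by dehydration to the α-methylene ketone and Michael capture by unreacted enolate, or ring closure may lag because the doubly ortho-substituted aroyl group is twisted out of conjugation. The fallback moves the C1 unit to the formate level and sets out from 14. Claisen formylation with ethyl formate and NaH in THF should give the hydroxymethylene ketone F1 as its sodium enolate. This enolate cannot dehydrate or dimerise, and on warming in DMF its oxygen should displace fluoride at C8a to give the isoflavone F2. Transfer hydrogenation of F2 with RuCl[(R,R)-TsDPEN](p-cymene) and HCO2H/Et3N should run as a cascade, conjugate reduction to 16 in the flask followed by the dynamic kinetic ketone reduction, and the route is rejoined at 17.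

2. Step 11. Hydride transfer to the carbonyl flanked by the peri C5 methoxy group may be slow relative to, or uncoupled from, C3 epimerisation, giving poor enantio- and diastereoselection. The fallback is a classical resolution and sets out from 16. Reduction with LiBH(sec-Bu)3 in THF at −78 °C should give the racemic cis-alcohol F3. Steglich esterification with (S)-O-methylmandelic acid (DCC, DMAP) and chromatographic separation of the diastereomers should give the (3R,4R) ester F4, and methanolysis with K2CO3 in MeOH returns to 17.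

3. Step 12. The xanthate of the very electron-rich C4 benzylic alcohol may ionise, leading to rearrangement to the S-alkyl dithiocarbonate or elimination to the isoflav-3-ene with loss of the C3 centre. The fallback avoids any leaving-group derivative and sets out from 17. Direct deoxygenation of the free benzylic alcohol with the trivalent titanium reagent Cp2TiCl (from Cp2TiCl2 and Mn dust, THF, reflux) should proceed by C–O homolysis of the titanium-bound alcohol and reduction/protonation of the benzylic radical. It returns to the route at 19 and replaces steps 12 and 13; this fallback makes no new compound (F0).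

**Further compounds**

F1 | step 10 | 2-[2,4-bis(methoxymethoxy)-3-(3-methylbut-2-en-1-yl)phenyl]-1-[3-(1,3-dioxolan-2-yl)-2-fluoro-6-methoxy-4-(methoxymethoxy)phenyl]-3-hydroxyprop-2-en-1-one | COCOc1ccc(C(=CO)C(=O)c2c(OC)cc(OCOC)c(C3OCCO3)c2F)c(OCOC)c1CC=C(C)C
F2 | step 10 | 3-[2,4-bis(methoxymethoxy)-3-(3-methylbut-2-en-1-yl)phenyl]-8-(1,3-dioxolan-2-yl)-5-methoxy-7-(methoxymethoxy)-4H-chromen-4-one | COCOc1ccc(-c2coc3c(C4OCCO4)c(OCOC)cc(OC)c3c2=O)c(OCOC)c1CC=C(C)C
F3 | step 11 | racemic cis-3-[2,4-bis(methoxymethoxy)-3-(3-methylbut-2-en-1-yl)phenyl]-8-(1,3-dioxolan-2-yl)-5-methoxy-7-(methoxymethoxy)chroman-4-ol | COc1cc(OCOC)c(C3OCCO3)c2c1C(O)C(c1ccc(OCOC)c(CC=C(C)C)c1OCOC)CO2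
F4 | step 11 | (3R,4R)-3-[2,4-bis(methoxymethoxy)-3-(3-methylbut-2-en-1-yl)phenyl]-8-(1,3-dioxolan-2-yl)-5-methoxy-7-(methoxymethoxy)chroman-4-yl (S)-2-methoxy-2-phenylacetate | COc1cc(OCOC)c(C3OCCO3)c2c1[C@H](OC(=O)[C@@H](OC)c1ccccc1)[C@H](c1ccc(OCOC)c(CC=C(C)C)c1OCOC)CO2
F0 | step 12 | none | none
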